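Ring B is disconnected at both bonds to the spiro carbon, C6–C7 and C6–C11. The key step exploits that C9 (Me, Cl) and C10 (Br) lie on the five-carbon chain C7–C11 whose two ends both join C6 of ring A, so the anti bromochloride can be made enantiopure on an open Z-allylic alcohol and brought in as a 1,5-bis-electrophile. One flask alkylates the C6 enolate of the dimedone vinylogous ester twice, closing ring B and setting C6. The precursor pair is 3-isobutoxy-5,5-dimethylcyclohex-2-enone and the (2S,3S)-bromochloro-1,5-bis(triflate), chosen over a dihalide so that both alkylations run cold.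

Key step: step 8

Remarks on the chemistry
- Numbering: the atom numbers of the target are kept in all spiro compounds (ring A: C1 to C6 with C14 on C1; ring B: C6 to C11, C9 with Me and Cl, C10 with Br).
- Descriptors: the chain stereocentres keep one geometry from 5 to 17; it reads (2S,3S) with O-substituted chain ends (a 1,5-diiodide of the same geometry would read 2R,3S), and C6 reads R or S as the CIP ranks of C1 and C5 change, without change of geometry.
- Ligand: the antipode of the Schiff base ligand in step 4 that gives (2S,3S)-5 is fixed by a test run on 4.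
- Target: 17 is the trans bromohydrin (C3–OH and C4–Br both equatorial on ring A); plain hydride reduction of such α-bromo ketones is expected to favour the cis isomer, so C3 is set under catalyst control.

Step 1
Reactants: 1 tert-butyl(but-3-yn-1-yloxy)dimethylsilane
Product: 2 methyl 5-[(tert-butyldimethylsilyl)oxy]pent-2-ynoate
Conditions: n-BuLi, THF, −78 °C; ClCO2Me, −78 → 0 °C
Reagents that add atoms: methyl chloroformate, COC(=O)Cl
Why: Deprotonation of the terminal alkyne and C-acylation of the lithium acetylide with a chloroformate is a standard ynoate synthesis that leaves the silyl ether untouched.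

Step 2
Reactants: 2 methyl 5-[(tert-butyldimethylsilyl)oxy]pent-2-ynoate
Product: 3 methyl (Z)-5-[(tert-butyldimethylsilyl)oxy]-3-methylpent-2-enoate
Conditions: Me2CuLi (from MeLi, CuI), THF, −78 °C; NH4Cl (aq.) at −78 °C
Reagents that add atoms: lithium dimethylcuprate, [Li+].C[Cu-]C
Why: syn-Carbocupration of the ynoate and protonation at −78 °C place the new methyl cis to the C2 hydrogen, so the ester is cis to the silyloxyethyl chain (Z alkene, which later puts C8 and C11 in one ring).

Step 3
Reactants: 3 methyl (Z)-5-[(tert-butyldimethylsilyl)oxy]-3-methylpent-2-enoate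
Product: 4 (Z)-5-[(tert-butyldimethylsilyl)oxy]-3-methylpent-2-en-1-ol
Conditions: i-Bu2AlH, CH2Cl2, −78 °C; aq. potassium sodium tartrate
Reagents that add atoms: none
Why: 1,2-Reduction of the enoate with i-Bu2AlH at −78 °C gives the allylic alcohol without touching the Z double bond or the silyl ether.

Step 4
Reactants: 4 (Z)-5-[(tert-butyldimethylsilyl)oxy]-3-methylpent-2-en-1-ol
Product: 5 (2S,3S)-2-bromo-5-[(tert-butyldimethylsilyl)oxy]-3-chloro-3-methylpentan-1-ol
Conditions: N-bromosuccinimide, ClTi(OiPr)3, Schiff base ligand 2-[(3,5-di-tert-butyl-2-hydroxybenzylidene)amino]-3,3-dimethyl-1,1-diphenylbutan-1-ol (20 mol%, antipode as in the remarks), hexanes, −20 °C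
Reagents that add atoms: N-bromosuccinimide, O=C1CCC(=O)N1Br; chlorotitanium triisopropoxide, CC(C)O[Ti](Cl)(OC(C)C)OC(C)C
Why: Catalytic enantioselective bromochlorination of an allylic alcohol: the titanium-bound alkoxide of 4 is brominated at C2 on the face set by the ligand and chloride is delivered anti to the tertiary carbon C3, so anti addition across the Z alkene fixes the relative and the catalyst the absolute configuration of both centres (future C10 and C9).

Step 5
Reactants: 5 (2S,3S)-2-bromo-5-[(tert-butyldimethylsilyl)oxy]-3-chloro-3-methylpentan-1-ol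
Product: 6 (2S,3S)-2-bromo-3-chloro-3-methylpentane-1,5-diol
Conditions: HF·pyridine, THF, 0 °C → rt
Reagents that add atoms: none
Why: Fluoride cleavage of the primary silyl ether under acidic, non-basic conditions cannot close an epoxide from the bromohydrin and does not solvolyse the tertiary chloride.

Step 6
Reactants: 6 (2S,3S)-2-bromo-3-chloro-3-methylpentane-1,5-diol
Product: 7 (2S,3S)-2-bromo-3-chloro-3-methylpentane-1,5-diyl bis(trifluoromethanesulfonate)
Conditions: (CF3SO2)2O, 2,6-lutidine, CH2Cl2, −78 °C; used at once
Reagents that add atoms: trifluoromethanesulfonic anhydride, O=S(=O)(OS(=O)(=O)C(F)(F)F)C(F)(F)F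
Why: Triflation of both primary alcohols gives the bis-electrophile in one operation; triflates are preferred to iodides because an iodide at C11 next to the C10 bromide would be prone to iodide-induced loss of both halogens and because triflates alkylate lithium enolates at −78 °C.

Step 7
Reactants: 8 dimedone (5,5-dimethylcyclohexane-1,3-dione)
Product: 9 3-isobutoxy-5,5-dimethylcyclohex-2-en-1-one
Conditions: i-BuOH, p-toluenesulfonic acid monohydrate (cat.), toluene, reflux, Dean–Stark
Reagents that add atoms: 2-methylpropan-1-ol, CC(C)CO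
Why: Acid-catalysed O-alkylation of the dimedone enol with azeotropic removal of water is the standard preparation of this vinylogous ester.

Step 8
Reactants: 9 3-isobutoxy-5,5-dimethylcyclohex-2-en-1-one; 7 (2S,3S)-2-bromo-3-chloro-3-methylpentane-1,5-diyl bis(trifluoromethanesulfonate)
Product: 11 (6R,9S,10S)-10-bromo-9-chloro-3-isobutoxy-5,5,9-trimethylspiro[5.5]undec-2-en-1-one, via C6-monoalkylated triflate 10 (not isolated)
Conditions: LiN(iPr)2 (1.05 equiv), THF, −78 °C; 7, −78 °C; then LiN(iPr)2 (1.1 equiv), −78 → −40 °C
Reagents that add atoms: none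
Why: Kinetic deprotonation of 9 gives the C6 lithium enolate, which displaces the unhindered C7 triflate (SN2) to give 10; the second portion of amide regenerates the now tertiary C6 enolate, which displaces the C11 triflate intramolecularly, so C6–C7, C6–C11 and ring B form in one flask. The closest known reaction type is the spiroannulation of ketone and vinylogous ester enolates with 1,5-dielectrophiles, and primary triflates are known to alkylate lithium enolates at −78 °C. Ring B closes by a 6-exo-tet displacement through a chair-like transition state. C6 is the only new stereocentre and is controlled by the C9 and C10 centres of the chain: the chair keeps the C10 bromine equatorial (axial, it would lie 1,3-syn to a substituent of C6), and in that chair the gem-dimethyl carbon C5 takes the equatorial and the planar enolate carbon C1 the axial site on ring B, which is the (6R) product. The step needs C7 to react before C11, C- rather than O-alkylation, and substitution faster than loss of HBr or HCl from the chain: C11 is β-branched and deactivated by the C10 bromine and is therefore left for the intramolecular step, O-alkylation would need an eight-membered ring, and the triflate leaving groups let both displacements run at or below −40 °C.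

Step 9
Reactants: 11 (6R,9S,10S)-10-bromo-9-chloro-3-isobutoxy-5,5,9-trimethylspiro[5.5]undec-2-en-1-one
Product: 13 (6R,9S,10S)-10-bromo-9-chloro-5,5,9-trimethyl-1-[(trimethylsilyl)methyl]spiro[5.5]undec-1-en-3-one, via tertiary carbinol 12 (not isolated)
Conditions: Me3SiCH2Li, CeCl3, THF, −78 °C; then 1 M HCl, THF, 0 °C
Reagents that add atoms: (trimethylsilyl)methyllithium, [Li]C[Si](C)(C)C
Why: Organocerium 1,2-addition to the hindered C1 carbonyl followed by acid hydrolysis of the enol ether with allylic transposition (Stork–Danheiser sequence) gives the C3 enone that carries C14 as a CH2SiMe3 group; no stereocentre is created, and the equatorial halogens of ring B have no antiperiplanar hydrogen and survive.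

Step 10
Reactants: 13 (6R,9S,10S)-10-bromo-9-chloro-5,5,9-trimethyl-1-[(trimethylsilyl)methyl]spiro[5.5]undec-1-en-3-one
Product: 15 (4S,6S,9S,10S)-4,10-dibromo-9-chloro-5,5,9-trimethyl-1-[(trimethylsilyl)methyl]spiro[5.5]undec-1-en-3-one, via silyl dienol ether 14 (not isolated)
Conditions: LiN(iPr)2, Me3SiCl, THF, −78 °C; N-bromosuccinimide, THF, −78 → 0 °C; chromatography
Reagents that add atoms: N-bromosuccinimide, O=C1CCC(=O)N1Br
Why: Kinetic α′-deprotonation at C4 and O-silylation give the cross-conjugated silyl dienol ether, which N-bromosuccinimide brominates at its terminal carbon C4 (α′-bromination of an enone); ring B offers C4 two nearly equal faces (its C7 and C11 arms differ only at remote C10), so both C4 epimers are expected, the (4S) epimer is isolated by chromatography and material of the other configuration can be returned to the mixture through its enolate (LiN(iPr)2, then AcOH).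

Step 11
Reactants: 15 (4S,6S,9S,10S)-4,10-dibromo-9-chloro-5,5,9-trimethyl-1-[(trimethylsilyl)methyl]spiro[5.5]undec-1-en-3-one
Product: 16 (4S,6S,9S,10S)-4,10-dibromo-9-chloro-5,5,9-trimethyl-1-methylidenespiro[5.5]undecan-3-one
Conditions: Bu4NF, AcOH, THF, −78 → −40 °C
Reagents that add atoms: none
Why: Fluoride cleaves the C14–Si bond of the γ-silyl enone and the dienolate is protonated by AcOH at C2 (kinetic α-protonation, a desilylative deconjugation), which leaves the exocyclic C1=C14 alkene while the cold buffered medium does not enolise C4.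

Step 12
Reactants: 16 (4S,6S,9S,10S)-4,10-dibromo-9-chloro-5,5,9-trimethyl-1-methylidenespiro[5.5]undecan-3-one
Product: 17 (3S,4S,6S,9S,10S)-4,10-dibromo-9-chloro-5,5,9-trimethyl-1-methylidenespiro[5.5]undecan-3-ol
Conditions: (R)-1-methyl-3,3-diphenyltetrahydro-1H,3H-pyrrolo[1,2-c][1,3,2]oxazaborole (0.5 equiv), catecholborane, toluene, −78 °C
Reagents that add atoms: none
Why: CBS reduction, in which the catalyst and not ring A chooses the carbonyl face: with the branched C4 side as the large and C2 as the small group the (R)-catalyst delivers hydride to the face cis to the C4 bromine and gives the (3S) alcohol with OH trans to Br, although the axial C5 methyl opposes that face; catecholborane leaves the exocyclic alkene alone.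

Compound list
1 | tert-butyl(but-3-yn-1-yloxy)dimethylsilane | C#CCCO[Si](C)(C)C(C)(C)C | starting material
2 | methyl 5-[(tert-butyldimethylsilyl)oxy]pent-2-ynoate | COC(=O)C#CCCO[Si](C)(C)C(C)(C)C | intermediate
3 | methyl (Z)-5-[(tert-butyldimethylsilyl)oxy]-3-methylpent-2-enoate | COC(=O)/C=C(\CCO[Si](C)(C)C(C)(C)C)C | intermediate
4 | (Z)-5-[(tert-butyldimethylsilyl)oxy]-3-methylpent-2-en-1-ol | OC/C=C(\CCO[Si](C)(C)C(C)(C)C)C | intermediate
5 | (2S,3S)-2-bromo-5-[(tert-butyldimethylsilyl)oxy]-3-chloro-3-methylpentan-1-ol | CC(C)(C)[Si](C)(C)OCC[C@](C)(Cl)[C@@H](Br)CO | intermediate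
6 | (2S,3S)-2-bromo-3-chloro-3-methylpentane-1,5-diol | OCC[C@](C)(Cl)[C@@H](Br)CO | intermediate
7 | (2S,3S)-2-bromo-3-chloro-3-methylpentane-1,5-diyl bis(trifluoromethanesulfonate) | O=S(=O)(OCC[C@](C)(Cl)[C@@H](Br)COS(=O)(=O)C(F)(F)F)C(F)(F)F | intermediate
8 | dimedone (5,5-dimethylcyclohexane-1,3-dione) | CC1(C)CC(=O)CC(=O)C1 | starting material
9 | 3-isobutoxy-5,5-dimethylcyclohex-2-en-1-one | CC(C)COC1=CC(=O)CC(C)(C)C1 | intermediate
10 | (2S,3S)-2-bromo-3-chloro-5-(4-isobutoxy-6,6-dimethyl-2-oxocyclohex-3-en-1-yl)-3-methylpentyl trifluoromethanesulfonate (both epimers at the ring carbon, future C6) | CC(C)COC1=CC(=O)C(CC[C@](C)(Cl)[C@@H](Br)COS(=O)(=O)C(F)(F)F)C(C)(C)C1 | intermediate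
11 | (6R,9S,10S)-10-bromo-9-chloro-3-isobutoxy-5,5,9-trimethylspiro[5.5]undec-2-en-1-one | CC(C)COC1=CC(=O)[C@@]2(CC[C@](C)(Cl)[C@@H](Br)C2)C(C)(C)C1 | intermediate
12 | (6R,9S,10S)-10-bromo-9-chloro-1-hydroxy-3-isobutoxy-5,5,9-trimethyl-1-[(trimethylsilyl)methyl]spiro[5.5]undec-2-ene (C1 epimers) | CC(C)COC1=CC(O)(C[Si](C)(C)C)[C@@]2(CC[C@](C)(Cl)[C@@H](Br)C2)C(C)(C)C1 | intermediate
13 | (6R,9S,10S)-10-bromo-9-chloro-5,5,9-trimethyl-1-[(trimethylsilyl)methyl]spiro[5.5]undec-1-en-3-one | O=C1C=C(C[Si](C)(C)C)[C@@]2(CC[C@](C)(Cl)[C@@H](Br)C2)C(C)(C)C1 | intermediate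
14 | (6R,9S,10S)-10-bromo-9-chloro-5,5,9-trimethyl-3-[(trimethylsilyl)oxy]-1-[(trimethylsilyl)methyl]spiro[5.5]undeca-1,3-diene | C[Si](C)(C)OC1=CC(C)(C)[C@]2(CC[C@](C)(Cl)[C@@H](Br)C2)C(C[Si](C)(C)C)=C1 | intermediate
15 | (4S,6S,9S,10S)-4,10-dibromo-9-chloro-5,5,9-trimethyl-1-[(trimethylsilyl)methyl]spiro[5.5]undec-1-en-3-one | O=C1C=C(C[Si](C)(C)C)[C@@]2(CC[C@](C)(Cl)[C@@H](Br)C2)C(C)(C)[C@@H]1Br | intermediate
16 | (4S,6S,9S,10S)-4,10-dibromo-9-chloro-5,5,9-trimethyl-1-methylidenespiro[5.5]undecan-3-one | C=C1CC(=O)[C@@H](Br)C(C)(C)[C@]12CC[C@](C)(Cl)[C@@H](Br)C2 | intermediate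
17 | (3S,4S,6S,9S,10S)-4,10-dibromo-9-chloro-5,5,9-trimethyl-1-methylidenespiro[5.5]undecan-3-ol | C=C1C[C@H](O)[C@@H](Br)C(C)(C)[C@]12CC[C@](C)(Cl)[C@@H](Br)C2 | target

Total step count: 12. Longest linear sequence: 11 steps (steps 1 to 6 and 8 to 12).

Steps most likely to fail

1. Step 8. What may go wrong: amide-induced loss of HBr, HCl or triflic acid from the open chain before carbon–carbon bond formation; deprotonation of 10 at C4 instead of the hindered C6, so that ring closure stalls; closure through the other chair, which inverts C6. The fallback makes the same two bonds one at a time with a single leaving group present. It sets out from 5 and comes back at 11. The C11 hydroxyl of 5 is protected with 4-methoxybenzyl trichloroacetimidate and catalytic 10-camphorsulfonic acid to give the PMB/silyl bis-ether F1. HF·pyridine frees the C7 hydroxyl to give the C7 alcohol F2, and (CF3SO2)2O with 2,6-lutidine gives the mono-triflate F3. The lithium enolate of 9 (LiN(iPr)2, THF, −78 °C) is alkylated with F3 to the isolated C6-alkylated PMB ether F4. 2,3-Dichloro-5,6-dicyano-1,4-benzoquinone in wet CH2Cl2 removes the PMB group to give the C11 alcohol F5. Triflation as in step 6 then gives 10, which is closed with KN(SiMe3)2 in THF at −78 °C to 11.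

2. Step 10. What may go wrong: no useful discrimination between the two faces of the dienol ether at C4, so that the separation of C4 epimers carries the whole burden, or the epimers do not separate as ketones. The fallback replaces chromatography of epimeric ketones by a catalyst-controlled kinetic resolution. It sets out from 13 and comes back at 15. 13 is brominated as in step 10 and the crude C4-epimer mixture is treated with (S)-1-methyl-3,3-diphenyltetrahydro-1H,3H-pyrrolo[1,2-c][1,3,2]oxazaborole and a deficit of catecholborane in toluene at −78 °C. The catalyst addresses the face that is open (anti to the axial C5 methyl) only in the (4S) epimer, which should be reduced first to the cis allylic alcohol F6. F6 is separated from unreacted ketone (an alcohol from a ketone) and oxidised with Dess–Martin periodinane in CH2Cl2 to 15; the recovered ketone is re-equilibrated through its enolate and recycled.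

3. Step 12. What may go wrong: hydride delivery from the sterically easier face (equatorial attack, anti to the axial C5 methyl) overrides catalyst control and the cis bromohydrin predominates. The fallback accepts that preference and inverts C3 afterwards. It sets out from 16 and comes back at 17. LiBH(s-Bu)3 in THF at −78 °C should attack equatorially and give the cis alcohol F7. Mitsunobu reaction of F7 with 4-nitrobenzoic acid, PPh3 and diisopropyl azodicarboxylate in toluene inverts C3 and gives the trans 4-nitrobenzoate F8; the axial C3–O bond of F7 is displaced from the unhindered equatorial direction. K2CO3 in MeOH at 0 °C cleaves F8 to 17.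

Further compounds
F1 | step 8 | tert-butyl{[(3S,4S)-4-bromo-3-chloro-5-[(4-methoxybenzyl)oxy]-3-methylpentyl]oxy}dimethylsilane | CC(C)(C)[Si](C)(C)OCC[C@](C)(Cl)[C@@H](Br)COCc1ccc(OC)cc1
F2 | step 8 | (3S,4S)-4-bromo-3-chloro-5-[(4-methoxybenzyl)oxy]-3-methylpentan-1-ol | OCC[C@](C)(Cl)[C@@H](Br)COCc1ccc(OC)cc1
F3 | step 8 | (3S,4S)-4-bromo-3-chloro-5-[(4-methoxybenzyl)oxy]-3-methylpentyl trifluoromethanesulfonate | FC(F)(F)S(=O)(=O)OCC[C@](C)(Cl)[C@@H](Br)COCc1ccc(OC)cc1
F4 | step 8 | 6-[(3S,4S)-4-bromo-3-chloro-5-[(4-methoxybenzyl)oxy]-3-methylpentyl]-3-isobutoxy-5,5-dimethylcyclohex-2-en-1-one (C6 epimers) | CC(C)COC1=CC(=O)C(CC[C@](C)(Cl)[C@@H](Br)COCc2ccc(OC)cc2)C(C)(C)C1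
F5 | step 8 | 6-[(3S,4S)-4-bromo-3-chloro-5-hydroxy-3-methylpentyl]-3-isobutoxy-5,5-dimethylcyclohex-2-en-1-one (C6 epimers) | CC(C)COC1=CC(=O)C(CC[C@](C)(Cl)[C@@H](Br)CO)C(C)(C)C1
F6 | step 10 | (3R,4S,6S,9S,10S)-4,10-dibromo-9-chloro-5,5,9-trimethyl-1-[(trimethylsilyl)methyl]spiro[5.5]undec-1-en-3-ol | C[Si](C)(C)CC1=C[C@@H](O)[C@@H](Br)C(C)(C)[C@]12CC[C@](C)(Cl)[C@@H](Br)C2
F7 | step 12 | (3R,4S,6S,9S,10S)-4,10-dibromo-9-chloro-5,5,9-trimethyl-1-methylidenespiro[5.5]undecan-3-ol | C=C1C[C@@H](O)[C@@H](Br)C(C)(C)[C@]12CC[C@](C)(Cl)[C@@H](Br)C2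
F8 | step 12 | (3S,4S,6S,9S,10S)-4,10-dibromo-9-chloro-5,5,9-trimethyl-1-methylidenespiro[5.5]undecan-3-yl 4-nitrobenzoate | C=C1C[C@H](OC(=O)c3ccc(cc3)[N+](=O)[O-])[C@@H](Br)C(C)(C)[C@]12CC[C@](C)(Cl)[C@@H](Br)C2
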